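**Retrosynthetic overview**

- The last bond made is C3 of the 5-oxo-2,5-dihydrofuran to C1 of the 3,4-dihydroxy-5-prenylphenyl ring, formed without protecting groups by laccase-mediated aerobic coupling of the C3–H butenolide with 3-prenylcatechol.
- Enabling feature: C3 is the β-carbon of the stable enol O–C4=C3 of the 4,5-dioxolactone, so it is a carbon nucleophile. The aryl ring is a 1,2-diol that an oxidase turns into an o-quinone whose C5 (para to the OH beside the prenyl group) is the open Michael position; tautomerisation then returns both catechol and enol.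
- The butenolide is the only ring that is built: C3–C4 by Claisen condensation of a 2-benzylmalate enolate with dimethyl oxalate, O1–C5 by lactonisation, then one Pd(0) operation removes the allyl ester (with decarboxylation) and the phenol allyl ether.
- The quaternary (S) centre comes from (S)-malic acid by self-regeneration of stereocentres: cis-pivalaldehyde dioxolanone, alkylation with the prenylated benzylic bromide.
- Prenyl groups: ortho-C-prenylation of a phenolate (benzyl arm) and directed ortho-lithiation/prenylation of bis-MOM catechol (catechol arm); both benzene rings are bought.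

Key step: step 14

Remarks on the chemistry:
- Ring numbering used throughout: O1, C2 (quaternary), C3, C4 (C–OH), C5 (C=O). Catechol numbering: C1(OH), C2(OH), C3(prenyl).
- "Prenyl" = 3-methylbut-2-en-1-yl; "allyl" = prop-2-en-1-yl.
- By the CIP rules the stereocentre as drawn is (S) (O1 > CO2Me > C3 > CH2Ar). This corresponds to (S)-malic acid when the benzyl group replaces H with retention.

**Route**

Step 1
Reactants: 1 methyl 4-hydroxybenzoate
Product: 3 methyl 4-hydroxy-3-prenylbenzoate, via sodium phenolate 2 (not isolated)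
Conditions: NaH (1.0 equiv), toluene, 0 °C to rt; prenyl bromide (1.0 equiv), rt
Reagents that add atoms: prenyl bromide (1-bromo-3-methylbut-2-ene), CC(C)=CCBr
Why: Ortho-C-alkylation of a phenoxide: as a tight sodium ion pair in a non-polar solvent the phenolate should attack the allylic bromide through the ring carbon ortho to oxygen (para is blocked) rather than through oxygen.

Step 2
Reactants: 3 methyl 4-hydroxy-3-prenylbenzoate
Product: 4 methyl 4-(allyloxy)-3-prenylbenzoate
Conditions: allyl bromide, K2CO3, acetone, reflux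
Reagents that add atoms: allyl bromide, C=CCBr
Why: Williamson ether synthesis; the allyl ether is stable to the strong bases ahead and leaves in the same Pd(0) step as the allyl ester.

Step 3
Reactants: 4 methyl 4-(allyloxy)-3-prenylbenzoate
Product: 5 [4-(allyloxy)-3-prenylphenyl]methanol
Conditions: DIBAL-H (2.5 equiv), CH2Cl2, −78 to 0 °C; Rochelle salt
Reagents that add atoms: none
Why: Hydride reduction of the ester to the benzylic alcohol with DIBAL-H, which leaves both alkenes untouched.

Step 4
Reactants: 5 [4-(allyloxy)-3-prenylphenyl]methanol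
Product: 6 1-(allyloxy)-4-(bromomethyl)-2-prenylbenzene
Conditions: CBr4, PPh3, CH2Cl2, 0 °C; used at once
Reagents that add atoms: carbon tetrabromide, BrC(Br)(Br)Br
Why: Appel reaction under neutral conditions, so no HBr is present to add to the prenyl alkene.

Step 5
Reactants: 7 (S)-malic acid
Product: 8 [(2S,4S)-2-tert-butyl-5-oxo-1,3-dioxolan-4-yl]acetic acid (cis)
Conditions: t-BuCHO, TsOH·H2O (cat.), H2SO4 (cat.), pentane, reflux, Dean–Stark; recrystallisation
Reagents that add atoms: pivalaldehyde, CC(C)(C)C=O
Why: Acid-catalysed acetalisation of the α-hydroxy acid (first stage of self-regeneration of stereocentres); the cis-dioxolanone is the thermodynamic isomer and should be purified by crystallisation, so the acetal centre is set by the malic acid centre.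

Step 6
Reactants: 8 [(2S,4S)-2-tert-butyl-5-oxo-1,3-dioxolan-4-yl]acetic acid + 6 1-(allyloxy)-4-(bromomethyl)-2-prenylbenzene
Product: 10 [(2S,4S)-4-{[4-(allyloxy)-3-prenylphenyl]methyl}-2-tert-butyl-5-oxo-1,3-dioxolan-4-yl]acetic acid (arylmethyl trans to tert-butyl), via dilithium enolate carboxylate 9 (not isolated)
Conditions: LiHMDS (2.2 equiv), THF, −78 °C; 6 (1.2 equiv), −78 to −20 °C; 1 M HCl
Reagents that add atoms: none
Why: Alkylation with self-regeneration of stereocentres: the planar dioxolanone enolate keeps the acetal centre, and the benzylic bromide should enter anti to the tert-butyl group, so ArCH2 takes the place of the former H (retention) and sets the quaternary centre.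

Step 7
Reactants: 10 [(2S,4S)-4-{[4-(allyloxy)-3-prenylphenyl]methyl}-2-tert-butyl-5-oxo-1,3-dioxolan-4-yl]acetic acid
Product: 11 (3S)-4-[4-(allyloxy)-3-prenylphenyl]-3-hydroxy-3-(methoxycarbonyl)butanoic acid
Conditions: NaOMe (2.2 equiv), MeOH, 0 °C to rt; 1 M HCl to pH 3
Reagents that add atoms: sodium methoxide, [Na+].[O-]C
Why: Methoxide transesterification of the lactone acetal releases pivalaldehyde and the tertiary alcohol while the side-chain acid is carried as its carboxylate; the quaternary centre cannot epimerise.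

Step 8
Reactants: 11 (3S)-4-[4-(allyloxy)-3-prenylphenyl]-3-hydroxy-3-(methoxycarbonyl)butanoic acid
Product: 12 4-allyl 1-methyl (2S)-2-{[4-(allyloxy)-3-prenylphenyl]methyl}-2-hydroxybutanedioate
Conditions: allyl bromide (1.1 equiv), KHCO3, DMF, rt
Reagents that add atoms: allyl bromide, C=CCBr
Why: SN2 O-alkylation of the carboxylate, which under bicarbonate conditions is far more nucleophilic than the hindered tertiary alcohol.

Step 9
Reactants: 12 4-allyl 1-methyl (2S)-2-{[4-(allyloxy)-3-prenylphenyl]methyl}-2-hydroxybutanedioate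
Product: 15 3-allyl 2-methyl (2S)-2-{[4-(allyloxy)-3-prenylphenyl]methyl}-4-hydroxy-5-oxo-2,5-dihydrofuran-2,3-dicarboxylate, via dilithium alkoxide enolate 13 (not isolated), via open-chain oxalyl adduct 14 (not isolated)
Conditions: LDA (2.3 equiv), THF, −78 to −40 °C; (CO2Me)2 (1.5 equiv), −78 to 0 °C; 1 M HCl, rt
Reagents that add atoms: dimethyl oxalate, COC(=O)C(=O)OC
Why: Crossed Claisen condensation of a Fráter–Seebach-type β-alkoxide ester dianion with dimethyl oxalate, followed by 5-exo-trig lactonisation of the tertiary hydroxyl onto the new α-keto ester; the lithium alkoxide is a poor leaving group, which should suppress β-elimination, and the product is held as its stable enol.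

Step 10
Reactants: 15 3-allyl 2-methyl (2S)-2-{[4-(allyloxy)-3-prenylphenyl]methyl}-4-hydroxy-5-oxo-2,5-dihydrofuran-2,3-dicarboxylate
Product: 17 methyl (2S)-4-hydroxy-2-[(4-hydroxy-3-prenylphenyl)methyl]-5-oxo-2,5-dihydrofuran-2-carboxylate, via butenolide-3-carboxylic acid 16 (not isolated)
Conditions: Pd(OAc)2 (5 mol %), PPh3 (20 mol %), HCO2H, Et3N, THF, rt to 40 °C; 1 M HCl wash
Reagents that add atoms: none
Why: Tsuji–Trost deallylation with formate as hydride donor: Pd(0) ionises both the allyl ester and the aryl allyl ether, the allyl units leave as propene, and the vinylogous β-keto acid 16 should lose CO2 to give the C3–H enol.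

Step 11
Reactants: 18 catechol (benzene-1,2-diol)
Product: 19 1,2-bis(methoxymethoxy)benzene
Conditions: MOMCl (2.5 equiv), i-Pr2NEt (3 equiv), CH2Cl2, 0 °C to rt
Reagents that add atoms: chloromethyl methyl ether, COCCl
Why: O-Alkylation of both phenols (MOM protection) installs the directing groups for lithiation.

Step 12
Reactants: 19 1,2-bis(methoxymethoxy)benzene
Product: 21 1,2-bis(methoxymethoxy)-3-prenylbenzene, via 3-lithio arene 20 (not isolated)
Conditions: n-BuLi (1.1 equiv), TMEDA, THF, 0 °C; CuI (10 mol %), prenyl bromide, −78 °C to rt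
Reagents that add atoms: prenyl bromide (1-bromo-3-methylbut-2-ene), CC(C)=CCBr
Why: Directed ortho-metalation next to an OMOM group, then copper-catalysed allylic substitution at the primary carbon of prenyl bromide (SN2) should give the linear prenyl arene.

Step 13
Reactants: 21 1,2-bis(methoxymethoxy)-3-prenylbenzene
Product: 22 3-prenylbenzene-1,2-diol (3-prenylcatechol)
Conditions: HCl (0.5 M) in MeOH, rt, under Ar
Reagents that add atoms: none
Why: Acid-catalysed acetal exchange with methanol removes both MOM groups; dilute acid at room temperature is chosen so that the ortho-prenyl phenol is not cyclised to a chroman.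

Step 14
Reactants: 17 methyl (2S)-4-hydroxy-2-[(4-hydroxy-3-prenylphenyl)methyl]-5-oxo-2,5-dihydrofuran-2-carboxylate + 22 3-prenylbenzene-1,2-diol
Product: 24 methyl (2S)-3-(3,4-dihydroxy-5-prenylphenyl)-4-hydroxy-2-[(4-hydroxy-3-prenylphenyl)methyl]-5-oxo-2,5-dihydrofuran-2-carboxylate, via 3-prenyl-o-benzoquinone 23 (not isolated)
Conditions: laccase (EC 1.10.3.2, low-potential fungal enzyme, e.g. Myceliophthora thermophila), O2 (1 atm), phosphate buffer pH 6.0/acetone 3:1, rt; 22 (1.3 equiv); Na2S2O4 wash
Reagents that add atoms: none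
Why: Proposed new method: the laccase (a multicopper oxidase) should oxidise only the catechol 22 with O2 to the o-quinone 23, the enol O–C4=C3 of 17 then adds through its β-carbon C3 to quinone C5 in a 1,4-fashion, and tautomerisation of the adduct restores both the aromatic catechol and the conjugated enol, which is the driving force. The closest known reaction type is the laccase-initiated oxidative Michael arylation of 1,3-dicarbonyl C–H acids with catechols; a 4-hydroxy-5-oxo-2,5-dihydrofuran enol as the carbon nucleophile goes beyond that precedent. No ring is closed and no stereocentre is formed; the quaternary C2 centre next to the reacting carbon carries no hydrogen and cannot epimerise. Three selectivities are needed: oxidation of the catechol but not of the monophenol, the enol or the alkenes (secured by the low redox potential of the enzyme, which matches only the 1,2-diol), attack at quinone C5 and not C4 (C4 lies beside the prenyl group and its enone is damped by that alkyl substituent), and C- rather than O-attack of the enol (soft enol carbon on a soft Michael acceptor, with rearomatisation making the C-adduct irreversible). Over-oxidation of the product catechol should be limited because its new vinylogous-ester substituent raises its oxidation potential above that of 22, which is kept in slight excess as a redox buffer, and any product quinone is reduced back in the dithionite wash.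

**Compound list**

1 | methyl 4-hydroxybenzoate | COC(=O)c1ccc(O)cc1 | starting material
2 | sodium 4-(methoxycarbonyl)phenolate | COC(=O)c1ccc([O-])cc1.[Na+] | intermediate
3 | methyl 4-hydroxy-3-(3-methylbut-2-en-1-yl)benzoate | COC(=O)c1ccc(O)c(CC=C(C)C)c1 | intermediate
4 | methyl 3-(3-methylbut-2-en-1-yl)-4-(prop-2-en-1-yloxy)benzoate | COC(=O)c1ccc(OCC=C)c(CC=C(C)C)c1 | intermediate
5 | [3-(3-methylbut-2-en-1-yl)-4-(prop-2-en-1-yloxy)phenyl]methanol | OCc1ccc(OCC=C)c(CC=C(C)C)c1 | intermediate
6 | 4-(bromomethyl)-2-(3-methylbut-2-en-1-yl)-1-(prop-2-en-1-yloxy)benzene | BrCc1ccc(OCC=C)c(CC=C(C)C)c1 | intermediate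
7 | (S)-malic acid | O[C@@H](CC(=O)O)C(=O)O | starting material
8 | [(2S,4S)-2-tert-butyl-5-oxo-1,3-dioxolan-4-yl]acetic acid (cis) | O=C1O[C@@H](C(C)(C)C)O[C@H]1CC(=O)O | intermediate
9 | dilithium enolate carboxylate of 8 (acetal centre retained) | [Li+].[Li+].[O-]C1=C(CC(=O)[O-])O[C@H](C(C)(C)C)O1 | intermediate
10 | [(2S,4S)-2-tert-butyl-4-{[3-(3-methylbut-2-en-1-yl)-4-(prop-2-en-1-yloxy)phenyl]methyl}-5-oxo-1,3-dioxolan-4-yl]acetic acid (arylmethyl trans to tert-butyl) | O=C1O[C@@H](C(C)(C)C)O[C@]1(CC(=O)O)Cc1ccc(OCC=C)c(CC=C(C)C)c1 | intermediate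
11 | (3S)-3-hydroxy-3-(methoxycarbonyl)-4-[3-(3-methylbut-2-en-1-yl)-4-(prop-2-en-1-yloxy)phenyl]butanoic acid | COC(=O)[C@@](CC(=O)O)(Cc1ccc(OCC=C)c(CC=C(C)C)c1)O | intermediate
12 | 1-methyl 4-(prop-2-en-1-yl) (2S)-2-hydroxy-2-{[3-(3-methylbut-2-en-1-yl)-4-(prop-2-en-1-yloxy)phenyl]methyl}butanedioate | COC(=O)[C@@](CC(=O)OCC=C)(Cc1ccc(OCC=C)c(CC=C(C)C)c1)O | intermediate
13 | dilithium alkoxide ester enolate of 12 | COC(=O)[C@@](C=C([O-])OCC=C)(Cc1ccc(OCC=C)c(CC=C(C)C)c1)[O-].[Li+].[Li+] | intermediate
14 | open-chain adduct of 12 carrying a methoxyoxalyl group on C3 (new CH centre undefined, present as its enolate) | COC(=O)[C@@](C(C(=O)OCC=C)C(=O)C(=O)OC)(Cc1ccc(OCC=C)c(CC=C(C)C)c1)O | intermediate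
15 | 2-methyl 3-(prop-2-en-1-yl) (2S)-4-hydroxy-2-{[3-(3-methylbut-2-en-1-yl)-4-(prop-2-en-1-yloxy)phenyl]methyl}-5-oxo-2,5-dihydrofuran-2,3-dicarboxylate | COC(=O)[C@@]1(Cc2ccc(OCC=C)c(CC=C(C)C)c2)OC(=O)C(O)=C1C(=O)OCC=C | intermediate
16 | (2S)-4-hydroxy-2-{[4-hydroxy-3-(3-methylbut-2-en-1-yl)phenyl]methyl}-2-(methoxycarbonyl)-5-oxo-2,5-dihydrofuran-3-carboxylic acid | COC(=O)[C@@]1(Cc2ccc(O)c(CC=C(C)C)c2)OC(=O)C(O)=C1C(=O)O | intermediate
17 | methyl (2S)-4-hydroxy-2-{[4-hydroxy-3-(3-methylbut-2-en-1-yl)phenyl]methyl}-5-oxo-2,5-dihydrofuran-2-carboxylate | COC(=O)[C@@]1(Cc2ccc(O)c(CC=C(C)C)c2)OC(=O)C(O)=C1 | intermediate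
18 | catechol (benzene-1,2-diol) | Oc1ccccc1O | starting material
19 | 1,2-bis(methoxymethoxy)benzene | COCOc1ccccc1OCOC | intermediate
20 | [2,3-bis(methoxymethoxy)phenyl]lithium | [Li]c1cccc(OCOC)c1OCOC | intermediate
21 | 1,2-bis(methoxymethoxy)-3-(3-methylbut-2-en-1-yl)benzene | COCOc1cccc(CC=C(C)C)c1OCOC | intermediate
22 | 3-(3-methylbut-2-en-1-yl)benzene-1,2-diol | Oc1cccc(CC=C(C)C)c1O | intermediate
23 | 3-(3-methylbut-2-en-1-yl)cyclohexa-3,5-diene-1,2-dione | O=C1C=CC=C(CC=C(C)C)C1=O | intermediate
24 | methyl (2S)-3-[3,4-dihydroxy-5-(3-methylbut-2-en-1-yl)phenyl]-4-hydroxy-2-{[4-hydroxy-3-(3-methylbut-2-en-1-yl)phenyl]methyl}-5-oxo-2,5-dihydrofuran-2-carboxylate | COC(=O)[C@@]1(Cc2ccc(O)c(CC=C(C)C)c2)OC(=O)C(O)=C1c1cc(O)c(O)c(CC=C(C)C)c1 | target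

**Step count and risks**

Total step count: 14. Longest linear sequence: 10 steps (steps 1–4, 6–10 and 14).

Steps most likely to fail:

1. Step 14 (proposed new method). The enol carbon may add too slowly, so that the o-quinone oligomerises or tautomerises to a quinone methide and electrocyclises. The attack may go to the wrong quinone carbon. The product catechol may be re-oxidised, with oxa-cyclisation of the enol oxygen or a second arylation.
Fallback by known chemistry, setting out from 17 and from 21 and coming back at 24: 17 would be brominated at the enol carbon C3 (NBS, 1.0 equiv, THF, −78 °C) to methyl (2R)-3-bromo-4-hydroxy-2-[(4-hydroxy-3-prenylphenyl)methyl]-5-oxo-2,5-dihydrofuran-2-carboxylate F1 (same spatial arrangement; the descriptor changes because Br raises the rank of C3). Both hydroxyls would be capped (MOMCl, i-Pr2NEt, CH2Cl2) to give the bis-MOM bromide F2. In parallel 21 would undergo sterically governed Ir-catalysed C–H borylation at C5, the only C–H with no ortho substituent ([Ir(OMe)(cod)]2, dtbpy, B2pin2, THF, 60 °C), to the pinacol boronate F3. Suzuki–Miyaura coupling of F2 with F3 (Pd(OAc)2, SPhos, K3PO4, toluene/H2O, 60 °C) should give the tetra-MOM ether F4, and dilute HCl in MeOH at rt would remove the four MOM groups to reach 24.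

2. Step 9. The dianion may undergo retro-aldol or β-elimination, the allyl ester enolate may rearrange (ester-enolate Claisen) on warming, or acylation may stop at oxygen without ring closure.
Fallback, setting out from 12 and coming back at 15: the order of bond formation is reversed. The tertiary alcohol of 12 would first be acylated with methyl chlorooxoacetate (Et3N, DMAP, CH2Cl2, 0 °C) to the mixed oxalate 4-allyl 1-methyl (2S)-2-{[4-(allyloxy)-3-prenylphenyl]methyl}-2-[(methoxyoxalyl)oxy]butanedioate F5. An intramolecular Dieckmann condensation under soft enolisation (TiCl4, Bu3N, CH2Cl2, −78 °C) would then close the C3–C4 bond onto the distal oxalate carbonyl to give 15.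

3. Step 1. O-Alkylation and double alkylation may compete with ortho-C-alkylation of the phenolate.
Fallback, setting out from 1 and coming back at 3: 1 would be O-alkylated with 3-chloro-3-methylbut-1-yne (K2CO3, KI, CuI cat., acetone, reflux) to methyl 4-[(2-methylbut-3-yn-2-yl)oxy]benzoate F6. Semi-hydrogenation (H2, Lindlar catalyst, quinoline, EtOAc) would give methyl 4-[(2-methylbut-3-en-2-yl)oxy]benzoate F7. An aromatic Claisen rearrangement (N,N-diethylaniline, 140 °C) would then deliver the prenyl group to the ortho carbon and give 3.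

Further compounds
F1 | step 14 | methyl (2R)-3-bromo-4-hydroxy-2-{[4-hydroxy-3-(3-methylbut-2-en-1-yl)phenyl]methyl}-5-oxo-2,5-dihydrofuran-2-carboxylate | COC(=O)[C@@]1(Cc2ccc(O)c(CC=C(C)C)c2)OC(=O)C(O)=C1Br
F2 | step 14 | methyl (2R)-3-bromo-4-(methoxymethoxy)-2-{[4-(methoxymethoxy)-3-(3-methylbut-2-en-1-yl)phenyl]methyl}-5-oxo-2,5-dihydrofuran-2-carboxylate | COC(=O)[C@@]1(Cc2ccc(OCOC)c(CC=C(C)C)c2)OC(=O)C(OCOC)=C1Br
F3 | step 14 | 2-[3,4-bis(methoxymethoxy)-5-(3-methylbut-2-en-1-yl)phenyl]-4,4,5,5-tetramethyl-1,3,2-dioxaborolane | COCOc1cc(B2OC(C)(C)C(C)(C)O2)cc(CC=C(C)C)c1OCOC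
F4 | step 14 | methyl (2S)-3-[3,4-bis(methoxymethoxy)-5-(3-methylbut-2-en-1-yl)phenyl]-4-(methoxymethoxy)-2-{[4-(methoxymethoxy)-3-(3-methylbut-2-en-1-yl)phenyl]methyl}-5-oxo-2,5-dihydrofuran-2-carboxylate | COC(=O)[C@@]1(Cc2ccc(OCOC)c(CC=C(C)C)c2)OC(=O)C(OCOC)=C1c1cc(OCOC)c(OCOC)c(CC=C(C)C)c1
F5 | step 9 | 1-methyl 4-(prop-2-en-1-yl) (2S)-2-[(2-methoxy-2-oxoacetyl)oxy]-2-{[3-(3-methylbut-2-en-1-yl)-4-(prop-2-en-1-yloxy)phenyl]methyl}butanedioate | COC(=O)[C@@](CC(=O)OCC=C)(Cc1ccc(OCC=C)c(CC=C(C)C)c1)OC(=O)C(=O)OC
F6 | step 1 | methyl 4-[(2-methylbut-3-yn-2-yl)oxy]benzoate | COC(=O)c1ccc(OC(C)(C)C#C)cc1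
F7 | step 1 | methyl 4-[(2-methylbut-3-en-2-yl)oxy]benzoate | COC(=O)c1ccc(OC(C)(C)C=C)cc1
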